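All runs were generated by integration on assumed constants; scatter was added.

| flask | solid substrate | remark | time |
|---|---|---|---|
| south-east | 0.050 M | the very flask that is asked about, followed so far |  |
| east | 0.025 M | run made earlier |  |
| flask | 0.050 M |  | 8.0 h |

| run | time / h | target / % | solid substrate / % |
|---|---|---|---|
| south-east | 0.833 | 1.8 | 97.5 |
| south-east | 1.50 | 4.7 | 93.1 |
| south-east | 2.50 | 7.1 | 90.7 |
| south-east | 3.00 | 7.7 | 87.9 |
| east | 0.833 | 3.8 | 93.3 |
| east | 1.50 | 7.7 | 88.6 |
| east | 2.50 | 13.8 | 81.8 |
| east | 3.00 | 15.7 | 76.5 |

(readings scatter by 0.5 percentage points)
* amount of target in percent of the solid substrate charged, at 1.5 h, 4.0 h and 8.0 h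
- as a solid, counted per litre of solution: solid substrate
- the numbers in the tables scatter by 0.5 percentage points (one standard deviation)
- at the start none of the solid substrate is in solution

**Reading a constant.** I had no rate constants for these flasks, so I read from the readings at 3.00 h a zero-order rate, meaning a loss per hour that doesn't change with the amount present. In the south-east flask c(solid substrate) had fallen at 2.02 mM h⁻¹, and in the east run, charged with half as much, at 1.96 mM h⁻¹, so I read the two losses as equal, each resting on readings that scatter by 0.5 percentage points.

**Solid lifetime.** Dividing a charge by that loss gives the solid lifetime, the time a charge lasts at the read rate, 24.8 h for the south-east flask. The asked time of 8.0 h is shorter, so I expected 67.7 % of the solid substrate still to stand at its end, and I kept the loss steady up to there.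

**Target share.** Target had appeared at 1.28 mM h⁻¹ in the south-east flask and 1.31 mM h⁻¹ in the east run, so by the readings of the south-east flask 63.6 % of the lost solid had shown up as target. Multiplying that share by the elapsed time over the lifetime, I reckoned 3.85 %, 10.3 % and 20.5 % of the charge as target at the three asked times.

**The forecast.** The forecast gave 4.2 %, 10.3 % and 20 % on the ground that “the rate doesn't depend on how much solid is present”, and its numbers stood above mine at the first time and below mine at the last.

**The flask.** The south-east flask gave 4.18 %, 10.2 % and 16.9 % of target, and at 8.00 h its starting material, standing at 12.4 %, was being made 2.37 times faster than it was used up, each step taken net.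

    starting material ⇌ target + by-product (K = 0.0119 M, k = 3.34 h⁻¹)
    solid substrate ⇌ starting material, rate k2*(cs2 - [starting material]) while solid is left; crystals form when [starting material] > cs2 (solubility = 43.0 mM, k = 0.0456 h⁻¹)
    2 starting material → self-condensation product (k = 0.163 L mol⁻¹ h⁻¹)

**Lifetime again.** The lifetime of 24.8 h had put the solid substrate of the south-east flask at 67.7 % at 8.00 h, and the flask held 70.6 %. For the east run the loss of the south-east flask gives a lifetime of 12.4 h, so 1.50 h should have left 87.9 % of that charge, and the reading at that time stood at 88.6 %.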